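## The problem

Albanin A (13) is a flavone: a chromen-4-one (rings A and C) with a 2,4-dihydroxyphenyl ring B on C2, a 3-methylbut-2-enyl (prenyl) group on C3 and hydroxyls on C5 and C7. It has no stereocentre and no stereogenic double bond, so the task is one of regiochemistry and functional-group tolerance only. The C2=C3 bond of ring C is tetrasubstituted and sits between an ortho-substituted aryl group and the prenyl chain, which argues for bringing the prenyl group in on the carbon that becomes C3 and against alkylating a finished flavone. Four phenols have to be set free at the end beside the trisubstituted prenyl alkene, which does not survive hydrogenolysis or strong Lewis acids; under protic acid the 2'-hydroxyl can add across it to give cyclic ethers. The protecting groups must therefore leave under neutral, non-reducing conditions. The enabling feature is the oxygen pattern of ring A: C5 and C8a are ortho and C7 is para to C4a, the carbon that carries the C4 carbonyl. All three oxygens can therefore enter by displacement of fluoride from a 2,4,6-trifluorobenzoyl unit, whose symmetry leaves no question as to which ortho fluorine closes ring C.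

## Retrosynthesis

**13 to 12.** The four O-H bonds of 13 are traced back to four allyl ethers in 12. Methyl ethers would need boron halides and benzyl ethers hydrogen, both of which attack the prenyl group, and acetal groups would need the acid that invites cyclisation of the 2'-hydroxyl onto the prenyl alkene. Allyl ethers leave with a zerovalent palladium catalyst and an amine under neutral conditions, and the C-bound prenyl group has no leaving group for that catalyst to ionise. The forward step must cleave four ethers without C-allylation of the electron-rich ring A.

**12 to 9 and 10.** The C5-O and C7-O bonds are cut, leading to difluorochromone 9 and two molecules of allyl alcohol (10). The alternative of carrying both ring A oxygens through the ring closure would weaken the activation of the arene and would need a differentiated, non-commercial ring A acid. Fluorine serves as a masked hydroxyl that also activates the closure. Both C-F bonds of 9 are conjugated with the C4 carbonyl, so the forward reaction is a double nucleophilic aromatic substitution, and using the allyl oxygen nucleophile makes all four protecting groups the same.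

**9 to 6 and 7 (through 8).** C3-C4 and O1-C8a are cut. The neighbouring O1-C2 cut (cyclodehydration of an ortho-hydroxyaryl diketone) would need a selectively protected phloroglucinol ketone and acid for the dehydration. A C3-prenyl cut would mean alkylating a hindered vinylic position late. The chosen cut joins a ring B ketone that already carries the prenyl chain (6) to commercial 2,4,6-trifluorobenzoyl chloride (7). The forward reaction must acylate the enolate of 6 at carbon to give diketone 8 and then let the enol oxygen displace an ortho fluoride. One ring and two skeletal bonds are made, and no selectivity question remains beyond C- versus O-acylation.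

**6 to 4 and 5.** The bond between the α-carbon of the ketone and the prenyl CH2 is cut, giving methyl ketone 4 and prenyl bromide (5). Ketone 4 enolises on one side only, so the forward alkylation has no regiochemical issue. It must stop at monoalkylation and take place at the primary carbon of 5.

**4 to 1 and 2 (through 3).** The two O-allyl bonds are cut to reach 2,4-dihydroxyacetophenone (1) and two molecules of allyl bromide (2). The forward double etherification passes through the 4-monoether 3, since the 2-hydroxyl is hydrogen-bonded to the ketone and reacts second.

## Roads not taken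

**Alternative 1:** Ring A is cut at four bonds (C8a-C8, C7-C8, C5-C6, C4a-C5) and built by a Danheiser benzannulation on a finished pyranone. Irradiation of pyranonyl diazoketone A2 would trigger a Wolff rearrangement, and the resulting ketene would combine with silyloxyalkyne A3 in a cycloaddition and electrocyclic cascade to give chromone A1, with a free 5-hydroxyl and a 7-silyl ether.
- Merits: the two ring A oxygens arrive already differentiated, which the chosen plan cannot offer, and the regiochemistry of the annulation is fixed by the mechanism.
- Weak points: A2 is a 2,3,6-trisubstituted 4-pyranone carrying both the prenyl group and a diazoacetyl group, and its preparation would take more steps than the whole chosen route. The pyranone chromophore and the prenyl alkene must both survive ultraviolet light. A3 is a sensitive reagent.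
- Comparison: the target needs no differentiation of the C5 and C7 oxygens, so this advantage buys nothing here. The chosen plan takes ring A intact from a commercial acid chloride (7) and closes ring C in the same operation.

**Alternative 2:** C3-C4 and O1-C2 are cut. With [RhCl2(C5Me5)]2 and Cu(OAc)2, the aldehyde C-H bond and the phenol O-H bond of salicylaldehyde A5 would add across aryl prenyl alkyne A6 (a C-H activation at trivalent rhodium) to give fully protected chromone A4.
- Merits: this is the most convergent road. Both substituents of ring C and all four oxygens are in place after one bond-forming step, and no oxygen has to be installed afterwards. In step economy at the ring-forming stage it is better than the chosen plan.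
- Weak points: A6 is a skipped enyne whose doubly activated CH2 can isomerise to an allene or conjugated enyne under hot metal-acetate conditions. Its aryl group is ortho-substituted and electron-rich, which puts the sense of alkyne insertion and the rate in doubt. Decarbonylation of the acyl-rhodium intermediate is a known leak. The acetal groups of A4 would have to leave with acid, although allyl groups could be used there as well.
- Comparison: the chosen plan pays one extra step (fluoride exchange). Against that it sets a regiochemistry that is fixed by connectivity rather than by insertion preference, both partners (6 and 7) that are at most two steps from commercial materials, and a chain in 6 that is an ordinary saturated ketone side chain and not an isomerisable enyne.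

**Alternative 3:** C4a-C5 is cut. Mg(OMe)2 would turn pyranonyl β-ketoester A8 into an extended enolate whose C4a attacks the ester carbonyl. Ring A would close in a biomimetic Claisen condensation and aromatise to 5,7-dihydroxychromone A7.
- Merits: the ring A phenols appear free, only two protecting groups remain, and no fluoride exchange is needed. In protecting-group economy it is better than the chosen plan.
- Weak points: A8, a prenylated pyranone with an acetoacetate side chain, is a long target in itself. Its active methylene can instead attack the C4 carbonyl in an aldol mode. Methoxide can open the pyranone, after which the chain can refold in several ways.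
- Comparison: the chosen plan removes four allyl groups rather than two protecting groups and needs step 4. In return ring A is bought rather than built, and its closure (9 from 8) has only one possible mode.

Key step: step 3

Remarks on the chemistry:
- The target has no stereogenic element, so no configuration has to be set.
- Ionised forms of numbered compounds (enolates, phenoxides, Meisenheimer adducts) are not numbered separately.
- Steps 1 and 4 each consume two equivalents of the same alkylating partner (2 and 10); the second equivalent is entered under the reagents that add atoms.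
- The partly deallylated phenols of step 5 form as a converging statistical mixture and are not numbered one by one.
- Monoether 11 is drawn as the C7 ether expected in DMF; displacement at C5 first would converge on 12 as well.

## Steps

Step 1
Reactants: 1 2,4-dihydroxyacetophenone; 2 allyl bromide
Product: 4 1-[2,4-bis(allyloxy)phenyl]ethanone, via 4-monoallyl ether 3 (not isolated)
Conditions: 2 (2.5 equiv in all), K2CO3 (3 equiv), DMF, 60 °C
Reagents that add atoms: allyl bromide (second equivalent, the same compound as 2), C=CCBr
Why: Twofold Williamson ether synthesis; the free 4-hydroxyl takes the first equivalent of 2 to give 3 and the hydrogen-bonded 2-hydroxyl takes the second on warming with excess 2, while carbonate in DMF favours O- over C-allylation.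

Step 2
Reactants: 4 1-[2,4-bis(allyloxy)phenyl]ethanone; 5 prenyl bromide (1-bromo-3-methylbut-2-ene)
Product: 6 1-[2,4-bis(allyloxy)phenyl]-5-methylhex-4-en-1-one
Conditions: LiN(i-Pr)2 (LDA, commercial solution), THF, −78 °C; then 5, −78 °C to 0 °C
Reagents that add atoms: none
Why: Alkylation of a kinetic lithium enolate (SN2); 4 can enolise on one side only, full deprotonation before the halide is added suppresses aldol self-condensation, 5 reacts at its primary carbon, and keeping 5 as the limiting component holds dialkylation down.

Step 3
Reactants: 6 1-[2,4-bis(allyloxy)phenyl]-5-methylhex-4-en-1-one; 7 2,4,6-trifluorobenzoyl chloride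
Product: 9 2-[2,4-bis(allyloxy)phenyl]-5,7-difluoro-3-(3-methylbut-2-enyl)chromen-4-one, via 2-prenyl-1,3-diketone 8 (not isolated)
Conditions: MgBr2·OEt2, i-Pr2NEt, CH2Cl2, 0 °C to rt; dilute aqueous HCl wash; then K2CO3, DMF, 80 °C
Reagents that add atoms: none
Why: MgBr2 binds the ketone oxygen and the ortho allyloxy oxygen of 6, which acidifies the α-methylene enough for i-Pr2NEt to remove a proton (soft enolisation), and the magnesium enolate is acylated at carbon by 7 because its oxygen is held in the chelate (Claisen-type C-aroylation of a ketone with an acid chloride). Diketone 8 is captured at once as its magnesium diketonate, which prevents a second acylation. After magnesium is washed out, K2CO3 in DMF gives the potassium enolate of 8, whose oxygen on the ring B side adds to the ipso carbon of an ortho C-F bond to give a Meisenheimer adduct stabilised by the C4 carbonyl and the other two fluorines; loss of fluoride forms O1-C8a. Ring C therefore closes by a six-membered intramolecular addition-elimination at an aromatic carbon (formally 6-exo-trig if the C8a-C8 π bond is taken as the acceptor), whereas the other enolate oxygen could only form a four-membered ring. The two ortho fluorines are equivalent and the para fluorine is out of reach, so one chromone should result. The closest known reaction type is the one-pot aroylation and fluoride displacement that makes chromones and 4-quinolones from 2-fluorobenzoyl chlorides. No stereocentre is set, since C2 of 8 is racemic and labile and becomes the trigonal C3 of 9. The step needs C- over O-acylation, which the magnesium chelate secures, and monoacylation, which the diketonate secures.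

Step 4
Reactants: 9 2-[2,4-bis(allyloxy)phenyl]-5,7-difluoro-3-(3-methylbut-2-enyl)chromen-4-one; 10 allyl alcohol
Product: 12 5,7-bis(allyloxy)-2-[2,4-bis(allyloxy)phenyl]-3-(3-methylbut-2-enyl)chromen-4-one, via 7-allyl ether 11 (not isolated)
Conditions: 10 (3 equiv), NaH (2.5 equiv), THF, 0 °C; then 9, DMF, 0 °C to 60 °C
Reagents that add atoms: allyl alcohol (second equivalent, the same compound as 10, used as its sodium alkoxide), C=CCO
Why: Double nucleophilic aromatic substitution (addition-elimination) by NaOCH2CH=CH2, one equivalent for each C-F bond; C7-F is para and C5-F ortho to the C4 carbonyl, the second displacement is slower after the first ether is in place and is driven by warming, and the aryl and prenyl groups on C2 and C3 shield the pyranone against conjugate addition.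

Step 5
Reactants: 12 5,7-bis(allyloxy)-2-[2,4-bis(allyloxy)phenyl]-3-(3-methylbut-2-enyl)chromen-4-one
Product: 13 albanin A, 2-(2,4-dihydroxyphenyl)-5,7-dihydroxy-3-(3-methylbut-2-enyl)chromen-4-one
Conditions: Pd(PPh3)4 (cat.), morpholine (excess), degassed THF, rt; work-up at pH 5 to 6
Reagents that add atoms: none
Why: Tsuji-Trost-type deallylation; zerovalent palladium ionises each aryl allyl ether to a phenoxide and a π-allyl complex that morpholine captures irreversibly, the C-bound prenyl alkene has no leaving group and is untouched, and the neutral medium avoids acid-induced cyclisation of the 2'-hydroxyl onto the prenyl group.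

## Compound list

1 | 2,4-dihydroxyacetophenone | CC(=O)c1ccc(O)cc1O | starting material
2 | allyl bromide (3-bromoprop-1-ene) | C=CCBr | starting material
3 | 1-[4-(allyloxy)-2-hydroxyphenyl]ethanone | CC(=O)c1ccc(OCC=C)cc1O | intermediate (not isolated)
4 | 1-[2,4-bis(allyloxy)phenyl]ethanone | CC(=O)c1ccc(OCC=C)cc1OCC=C | intermediate
5 | prenyl bromide (1-bromo-3-methylbut-2-ene) | CC(C)=CCBr | starting material
6 | 1-[2,4-bis(allyloxy)phenyl]-5-methylhex-4-en-1-one | CC(C)=CCCC(=O)c1ccc(OCC=C)cc1OCC=C | intermediate
7 | 2,4,6-trifluorobenzoyl chloride | O=C(Cl)c1c(F)cc(F)cc1F | starting material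
8 | 1-[2,4-bis(allyloxy)phenyl]-2-(3-methylbut-2-enyl)-3-(2,4,6-trifluorophenyl)propane-1,3-dione (racemic at C2, in equilibrium with its enols) | CC(C)=CCC(C(=O)c1ccc(OCC=C)cc1OCC=C)C(=O)c1c(F)cc(F)cc1F | intermediate (not isolated)
9 | 2-[2,4-bis(allyloxy)phenyl]-5,7-difluoro-3-(3-methylbut-2-enyl)chromen-4-one | CC(C)=CCc1c(-c2ccc(OCC=C)cc2OCC=C)oc2cc(F)cc(F)c2c1=O | intermediate
10 | allyl alcohol (prop-2-en-1-ol) | C=CCO | starting material
11 | 7-(allyloxy)-2-[2,4-bis(allyloxy)phenyl]-5-fluoro-3-(3-methylbut-2-enyl)chromen-4-one | CC(C)=CCc1c(-c2ccc(OCC=C)cc2OCC=C)oc2cc(OCC=C)cc(F)c2c1=O | intermediate (not isolated)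
12 | 5,7-bis(allyloxy)-2-[2,4-bis(allyloxy)phenyl]-3-(3-methylbut-2-enyl)chromen-4-one | CC(C)=CCc1c(-c2ccc(OCC=C)cc2OCC=C)oc2cc(OCC=C)cc(OCC=C)c2c1=O | intermediate
13 | albanin A, 2-(2,4-dihydroxyphenyl)-5,7-dihydroxy-3-(3-methylbut-2-enyl)chromen-4-one (no stereocentre) | CC(C)=CCc1c(-c2ccc(O)cc2O)oc2cc(O)cc(O)c2c1=O | target

## Step count and risks

Total: 5 steps. Longest linear sequence: 5 steps (1 to 13); 2, 5, 7 and 10 are commercial.

**Step 3 (key step).**
- What may go wrong: acylation at the enolate oxygen or sluggish enolisation of the α-substituted ketone; a second acylation if the diketonate is not formed cleanly; magnesium-assisted loss of the allyl group ortho to the ketone if the mixture is warmed; in the closure stage, retro-Claisen cleavage of 8 by wet carbonate or intermolecular displacement of the para fluorine.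
- Fallback: it sets out from 4 and comes back at 12, so that the prenyl group enters last and the aroylation is run on the unhindered methyl ketone. Ketone 4 would be deprotonated with LiN(SiMe3)2 (2 equivalents, THF, −78 °C) and aroylated with 7 to give 1-[2,4-bis(allyloxy)phenyl]-3-(2,4,6-trifluorophenyl)propane-1,3-dione F1. K2CO3 in DMF should close this to 2-[2,4-bis(allyloxy)phenyl]-5,7-difluorochromen-4-one F2. NaOCH2CH=CH2 made from 10 (two equivalents) would then lead, through 7-(allyloxy)-2-[2,4-bis(allyloxy)phenyl]-5-fluorochromen-4-one F3, to 5,7-bis(allyloxy)-2-[2,4-bis(allyloxy)phenyl]chromen-4-one F4. Deprotonation of F4 at C3 with LiN(i-Pr)2 at −78 °C, a known metalation of flavones, and capture with 5 should give 12.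

**Step 2.**
- What may go wrong: proton transfer between the product ketone and unreacted enolate, leading to dialkylation and recovered 4.
- Fallback: it sets out from 4 and comes back at 6. Condensation of 4 with 1,1-dimethylhydrazine would give 1-[2,4-bis(allyloxy)phenyl]ethanone N,N-dimethylhydrazone F5 (mixture of C=N isomers, immaterial). Its azaenolate (LiN(i-Pr)2, THF, 0 °C) alkylates once with 5 to give 1-[2,4-bis(allyloxy)phenyl]-5-methylhex-4-en-1-one N,N-dimethylhydrazone F6. Two-phase hydrolysis with aqueous oxalic acid and ether should release 6.

**Step 4.**
- What may go wrong: the displacement at the second position may stall once the first ether donates into the ring; under the heating then needed, the alkoxide may add to C2 and open the pyranone.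
- Fallback: it sets out from 6 and comes back at 12, with the ring A oxygens in place before the closure. 5-Fluorobenzene-1,3-diol F7 would be allylated with 2 (two equivalents) and K2CO3 to 1,3-bis(allyloxy)-5-fluorobenzene F8. Vilsmeier-Haack formylation (POCl3, DMF), directed para to one ether and ortho to the other, should give 2,4-bis(allyloxy)-6-fluorobenzaldehyde F9. Pinnick oxidation (NaClO2, NaH2PO4, 2-methylbut-2-ene) would give 2,4-bis(allyloxy)-6-fluorobenzoic acid F10, and oxalyl chloride with catalytic DMF would give 2,4-bis(allyloxy)-6-fluorobenzoyl chloride F11. Acylation of 6 with F11 under the conditions of step 3 would give 1-[2,4-bis(allyloxy)-6-fluorophenyl]-3-[2,4-bis(allyloxy)phenyl]-2-(3-methylbut-2-enyl)propane-1,3-dione F12. Its closure with K2CO3 in DMF, at a higher temperature because the arene is less activated, should give 12 directly.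

**Step 5.**
- What may go wrong: C-allylation of the electron-rich ring A phenoxide (C6 or C8) by the π-allyl palladium cation if capture by morpholine lags; slow cleavage of the ether on C5 next to the carbonyl.
- Fallback: it sets out from 12 and comes back at 13 and avoids allyl cations altogether. Isomerisation of the four allyl ethers with [Ir(cod)(PMePh2)2]PF6 (activated with H2, THF, rt), which leaves trisubstituted alkenes alone, would give 2-{2,4-bis[(E)-prop-1-enyloxy]phenyl}-5,7-bis[(E)-prop-1-enyloxy]-3-(3-methylbut-2-enyl)chromen-4-one F13. Hydrolysis of the enol ethers with dilute HCl in aqueous THF at room temperature, too mild to protonate the prenyl alkene at a useful rate, should give 13.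

## Further compounds

F1 | step 3 | 1-[2,4-bis(allyloxy)phenyl]-3-(2,4,6-trifluorophenyl)propane-1,3-dione | O=C(CC(=O)c1c(F)cc(F)cc1F)c1ccc(OCC=C)cc1OCC=C
F2 | step 3 | 2-[2,4-bis(allyloxy)phenyl]-5,7-difluorochromen-4-one | O=c1cc(-c2ccc(OCC=C)cc2OCC=C)oc2cc(F)cc(F)c12
F3 | step 3 | 7-(allyloxy)-2-[2,4-bis(allyloxy)phenyl]-5-fluorochromen-4-one | O=c1cc(-c2ccc(OCC=C)cc2OCC=C)oc2cc(OCC=C)cc(F)c12
F4 | step 3 | 5,7-bis(allyloxy)-2-[2,4-bis(allyloxy)phenyl]chromen-4-one | O=c1cc(-c2ccc(OCC=C)cc2OCC=C)oc2cc(OCC=C)cc(OCC=C)c12
F5 | step 2 | 1-[2,4-bis(allyloxy)phenyl]ethanone N,N-dimethylhydrazone | CC(=NN(C)C)c1ccc(OCC=C)cc1OCC=C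
F6 | step 2 | 1-[2,4-bis(allyloxy)phenyl]-5-methylhex-4-en-1-one N,N-dimethylhydrazone | CC(C)=CCCC(=NN(C)C)c1ccc(OCC=C)cc1OCC=C
F7 | step 4 | 5-fluorobenzene-1,3-diol | Oc1cc(O)cc(F)c1
F8 | step 4 | 1,3-bis(allyloxy)-5-fluorobenzene | C=CCOc1cc(F)cc(OCC=C)c1
F9 | step 4 | 2,4-bis(allyloxy)-6-fluorobenzaldehyde | O=Cc1c(F)cc(OCC=C)cc1OCC=C
F10 | step 4 | 2,4-bis(allyloxy)-6-fluorobenzoic acid | OC(=O)c1c(F)cc(OCC=C)cc1OCC=C
F11 | step 4 | 2,4-bis(allyloxy)-6-fluorobenzoyl chloride | O=C(Cl)c1c(F)cc(OCC=C)cc1OCC=C
F12 | step 4 | 1-[2,4-bis(allyloxy)-6-fluorophenyl]-3-[2,4-bis(allyloxy)phenyl]-2-(3-methylbut-2-enyl)propane-1,3-dione | CC(C)=CCC(C(=O)c1ccc(OCC=C)cc1OCC=C)C(=O)c1c(F)cc(OCC=C)cc1OCC=C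
F13 | step 5 | 2-{2,4-bis[(E)-prop-1-enyloxy]phenyl}-5,7-bis[(E)-prop-1-enyloxy]-3-(3-methylbut-2-enyl)chromen-4-one | CC(C)=CCc1c(-c2ccc(O/C=C/C)cc2O/C=C/C)oc2cc(O/C=C/C)cc(O/C=C/C)c2c1=O
A1 | alternative 1 | 2-[2,4-bis(methoxymethoxy)phenyl]-5-hydroxy-3-(3-methylbut-2-enyl)-7-(triisopropylsilyloxy)chromen-4-one | CC(C)=CCc1c(-c2ccc(OCOC)cc2OCOC)oc2cc(O[Si](C(C)C)(C(C)C)C(C)C)cc(O)c2c1=O
A2 | alternative 1 | 2-(2-diazoacetyl)-6-[2,4-bis(methoxymethoxy)phenyl]-5-(3-methylbut-2-enyl)pyran-4-one | CC(C)=CCc1c(-c2ccc(OCOC)cc2OCOC)oc(C(=O)C=[N+]=[N-])cc1=O
A3 | alternative 1 | (triisopropylsilyloxy)ethyne | C#CO[Si](C(C)C)(C(C)C)C(C)C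
A4 | alternative 2 | 5,7-bis(methoxymethoxy)-2-[2,4-bis(methoxymethoxy)phenyl]-3-(3-methylbut-2-enyl)chromen-4-one | CC(C)=CCc1c(-c2ccc(OCOC)cc2OCOC)oc2cc(OCOC)cc(OCOC)c2c1=O
A5 | alternative 2 | 2-hydroxy-4,6-bis(methoxymethoxy)benzaldehyde | O=Cc1c(O)cc(OCOC)cc1OCOC
A6 | alternative 2 | 2,4-bis(methoxymethoxy)-1-(5-methylhex-4-en-1-ynyl)benzene | CC(C)=CCC#Cc1ccc(OCOC)cc1OCOC
A7 | alternative 3 | 2-[2,4-bis(methoxymethoxy)phenyl]-5,7-dihydroxy-3-(3-methylbut-2-enyl)chromen-4-one | CC(C)=CCc1c(-c2ccc(OCOC)cc2OCOC)oc2cc(O)cc(O)c2c1=O
A8 | alternative 3 | methyl 4-{6-[2,4-bis(methoxymethoxy)phenyl]-5-(3-methylbut-2-enyl)-4-oxopyran-2-yl}-3-oxobutanoate | COC(=O)CC(=O)Cc1cc(=O)c(CC=C(C)C)c(-c2ccc(OCOC)cc2OCOC)o1
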